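**Numbering used throughout.** Ring A: C1 (CH2OH), C2 (Br), C3 (ether oxygen), C4 (OH), C5 (Br), C6 (H). Ring B: C1' (ether oxygen), C2' (CH2OH), C3' (H), C4' (Br), C5' (OH), C6' (OH). Compounds are numbered 1–20 as in the steps and the compound list.

## Analysis of the target

The target is a diaryl ether of two brominated hydroxybenzyl alcohols and has no stereocentre. The ether oxygen joins C3 of ring A to C1' of ring B, and all four positions ortho to it are substituted (C2–Br, C4–OH, C2'–CH2OH, C6'–OH). A direct aryl–oxygen coupling of two complete arenes would therefore be strongly hindered. Ring B is pentasubstituted, with the ether oxygen, two hydroxyls, a bromine and a hydroxymethyl group in a fixed order, so its regiochemistry must also be secured. The sensitive groups are the catechol of ring B (oxidation), the two benzylic alcohols that each lie para to a free phenol (C1/C4 and C2'/C5', prone to quinone methide formation), and three aryl bromides (reduction, metal exchange). The plan rests on the run C1'(O-aryl)–C6'(O)–C5'(O) of ring B, which is the pattern of a ketone with an aryloxy group on one α-carbon and a methoxy group on the other. C2' with its attached carbon corresponds to the ketone carbon and carboxyl carbon of a pyruvate. Ring B can therefore be built as a cyclohexenone around a C1'–O bond made by SN2 at an sp3 carbon, and aromatised afterwards.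

## Retrosynthetic reasoning

**20 ⇐ 19 ⇐ 18.** The two hydroxymethyl groups are traced back to methyl esters and the three phenols to methyl ethers. The esters deactivate both rings during the electrophilic steps and survive Lewis acids. The fragile para-hydroxybenzyl alcohols then appear only in the last step, by hydride reduction of triphenol 19, which comes from 18 by Lewis acid cleavage of the three aryl methyl ethers.

**18 ⇐ 17 ⇐ 16.** The C4'–Br bond is cut next. In 17, C4' is ortho to the C5' methoxy group, para to the ether oxygen and meta to the ester, so an electrophile should go there. The C6' oxygen must be capped first (16 to 17), because a free C6' hydroxyl would direct to its para position C3'.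

**16 ⇐ 15.** The aromaticity of ring B is removed. Phenol 16 is the dehydrogenation product of cyclohexenone 15, in which C6' is a ketone, C1'=C2' is the only ring double bond and C3', C4', C5' are sp3. The forward step must remove two hydrogens and let the ring tautomerise.

**15 ⇐ 10 + 12 (through 13 and 14).** Two ring bonds of 15 are cut: C1'=C2' as an aldol condensation and C3'–C4' as a conjugate addition. This gives the 1-methoxyvinyl ketone 10, which holds C1', C6', C5', C4' and the complete ring A, and the silyl enol ether 12, which holds C3', C2' and the ester carbon. The cut is made here because it leaves the hindered ether as an ordinary α-aryloxy ketone. It also places the ester and all three ring B oxygens by connectivity, without any aromatic substitution. The forward reaction must add 12 to the terminal carbon of 10 to give the open-chain adduct 13, then close C1' onto the C2' keto ester (14) and dehydrate.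

**10 ⇐ 9 ⇐ 5 + 8.** The enol ether of 10 is traced to the dimethyl ketal 9 by loss of one methoxy group as the alcohol. The ketal protects the reactive enone during ether formation. The C1'–O bond of 9 is then cut as an SN2 displacement of bromide from the α-bromo ketone 8 by the phenoxide of 5. A hindered phenol attacks a primary carbon far more easily than it couples to a tetrasubstituted arene.

**8 ⇐ 6 (through 7) and 12 ⇐ 11.** Bromo ketone 8 comes from the ketal ketone 6, which can enolise only toward its acetyl methyl group. Bromination of its silyl enol ether 7 avoids acid and over-bromination. The silyl enol ether 12 comes from methyl pyruvate 11 by silylation.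

**5 ⇐ 4 ⇐ 3 ⇐ 2 ⇐ 1.** Ring A phenol 5 is traced to the bromophenol aldehyde 1. The missing C5 bromine is introduced ortho to the C4 methoxy group after the C3 hydroxyl is masked as the acetate 2. A free C3 hydroxyl would direct to C6. Oxidation of aldehyde 3 to acid 4, then esterification with loss of the acetate, gives 5.

## Alternatives that were turned down

**Alternative 1:** This route cuts the C3–O and C2–Br bonds of ring A together, on a C2–C3 aryne that carries boron at C4.
- Forward key step: halogen–magnesium exchange on the iodo triflate A2 releases the aryne. The magnesium phenolate of the ring B phenol A3 adds at C3, next to boron. The C2 arylmagnesium is then trapped by an electrophilic bromine source to give the diaryl ether A1. No ring is formed.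
- For: it is the most convergent plan. Both rings are used as complete arenes, an aryne is indifferent to ortho crowding on the electrophile, and the C2 bromine arrives in the same operation. The boron later becomes the C4 hydroxyl, which directs the last bromine to C5.
- Against: A2 is a contiguously tetrasubstituted arene that needs its own multistep synthesis. The phenolate of A3 is flanked on both sides and is a weak nucleophile as its magnesium salt, so the exchange reagent competes for the aryne. The aryl bromide of A3 must survive that reagent. The C2 carbanion sits between two substituents and may be protonated before it is brominated. The regiochemistry depends on aryne distortion, not on connectivity.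
- Comparison: Alternative 1 is stronger on convergence and probably on step count. The chosen route offers instead an ether bond made by a phenoxide on a primary α-bromo ketone, with no regiochemical question at that step.

**Alternative 2:** This route cuts C1'–C6' and C2'–C3' of ring B as a [4+2] cycloaddition of the furan A5 with the aryloxy alkynoate A6.
- Forward key step: cycloaddition gives a 7-oxanorbornadiene, and acid opens the oxygen bridge to the ring B phenol A4.
- For: ring B arrives with all six substituents, including the C4' bromine and the free C6' hydroxyl, so neither dehydrogenation nor a late bromination is needed. The bridge should open the right way, because a cation at C3' is stabilised through both the C5' methoxy and the C1' aryloxy group. The polarity of the partners also matches the required regiochemistry.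
- Against: A5 is an acid-labile, electron-rich furan that is not a stock compound, and furans are reluctant, reversible dienes. A6 is an ynol ether, whose oxygen donor makes the alkyne a poor dienophile and a hydrolytically fragile one. A6 must itself be made from the hindered ring A phenol by alkynyl ether chemistry, which is harder than the alkylation of 5 with 8.
- Comparison: Alternative 2 is stronger on step economy after the key step. The chosen route offers stable, easily made partners and a ring closure whose regiochemistry follows from the connectivity of 13.

**Alternative 3:** This route cuts C2–C3 and C6–C1 of ring A as a [4+2] cycloaddition of the oxygenated diene A8, which carries ring B as its aryloxy group, with the bromoalkynoate A9.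
- Forward key step: cycloaddition, then loss of methanol and of the silyl group, aromatises the new ring to phenol A7.
- For: the polarised diene and dienophile should pair reliably (nucleophilic terminus C3 to the bromine-bearing carbon C2). The C2 bromine and C1 ester are set in the step, and the C4 hydroxyl emerges free to direct bromination to C5.
- Against: aromatisation needs a 1,4-elimination across C3 and C6 of the cycloadduct. C3 carries the aryloxy group and C6 the methoxy group, and an electron-poor aryloxide is the better leaving group, so loss of ring B competes and would cut the ether just formed. The bulky aryloxy group at the diene terminus should slow the cycloaddition. A8 still has to be made from an α-aryloxy ketone, so the ether is formed by the same SN2 logic as in the chosen route, and ring B has to be prepared separately in full.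
- Comparison: the length is similar. Alternative 3 is as strong on regiocontrol of the ring-forming step but weaker because that step puts the ether at risk. In the chosen route the aryloxy group sits on a carbon from which it cannot be eliminated during ring formation or aromatisation.

Key step: step 9

Remark: the target is achiral. The one stereocentre that appears on the way (C5' in 13–15) is carried as the racemate and is destroyed in step 10. Compounds 1, 6 and 11 are taken as purchasable.

## Route

Step 1
Reactants: 1 2-bromo-3-hydroxy-4-methoxybenzaldehyde (2-bromoisovanillin)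
Product: 2 3-acetoxy-2-bromo-4-methoxybenzaldehyde
Conditions: Ac2O, pyridine, DMAP (cat.), CH2Cl2, 0 °C → rt
Reagents that add atoms: acetic anhydride, CC(=O)OC(C)=O
Why: O-acylation of the phenol; the acetate turns the strongly para-directing C3 hydroxyl into a weak donor, so that the C4 methoxy group controls the next substitution.

Step 2
Reactants: 2 3-acetoxy-2-bromo-4-methoxybenzaldehyde
Product: 3 3-acetoxy-2,5-dibromo-4-methoxybenzaldehyde
Conditions: Br2, NaOAc, Fe powder (cat.), AcOH, 60 °C
Reagents that add atoms: bromine, BrBr
Why: Electrophilic aromatic bromination; C5 is ortho to the methoxy group (whose para position is blocked by the formyl group), meta to the formyl group and para to the C2 bromine, whereas C6 is ortho to the formyl group and activated only by the weak acetoxy donor, so C5 should be substituted.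

Step 3
Reactants: 3 3-acetoxy-2,5-dibromo-4-methoxybenzaldehyde
Product: 4 3-acetoxy-2,5-dibromo-4-methoxybenzoic acid
Conditions: NaClO2, NaH2PO4, 2-methylbut-2-ene, t-BuOH/H2O, rt
Reagents that add atoms: sodium chlorite, [Na+].[O-]Cl=O
Why: Pinnick oxidation of the aldehyde to the acid; the buffered medium leaves the aryl acetate and the bromides alone, and the alkene scavenger removes hypochlorous acid before it can chlorinate the ring.

Step 4
Reactants: 4 3-acetoxy-2,5-dibromo-4-methoxybenzoic acid
Product: 5 methyl 2,5-dibromo-3-hydroxy-4-methoxybenzoate
Conditions: H2SO4 (cat.), MeOH, reflux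
Reagents that add atoms: methanol, CO
Why: Fischer esterification of the acid, with acid-catalysed methanolysis of the aryl acetate in the same operation, frees the C3 hydroxyl for ether formation.

Step 5
Reactants: 6 3,3-dimethoxybutan-2-one
Product: 8 1-bromo-3,3-dimethoxybutan-2-one, via silyl enol ether 7 (not isolated)
Conditions: LiN(i-Pr)2, Me3SiCl, THF, −78 °C; then N-bromosuccinimide, −78 → 0 °C
Reagents that add atoms: N-bromosuccinimide, O=C1CCC(=O)N1Br
Why: The ketone can enolise only toward its acetyl methyl group, so silyl enol ether formation and electrophilic bromination give the monobromo ketone without acid, which keeps the ketal intact and avoids dibromination.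

Step 6
Reactants: 5 methyl 2,5-dibromo-3-hydroxy-4-methoxybenzoate; 8 1-bromo-3,3-dimethoxybutan-2-one
Product: 9 methyl 2,5-dibromo-3-(3,3-dimethoxy-2-oxobutoxy)-4-methoxybenzoate
Conditions: K2CO3, acetone, 50 °C
Reagents that add atoms: none
Why: Williamson ether synthesis forms the O–C1' bond; the carbonyl accelerates SN2 at the primary CH2Br, the quaternary ketal carbon on the other side rules out a Favorskii pathway, and the hindered phenoxide meets an unhindered carbon.

Step 7
Reactants: 9 methyl 2,5-dibromo-3-(3,3-dimethoxy-2-oxobutoxy)-4-methoxybenzoate
Product: 10 methyl 2,5-dibromo-4-methoxy-3-[(3-methoxy-2-oxobut-3-en-1-yl)oxy]benzoate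
Conditions: TsOH (cat., anhydrous), BHT (trace), toluene, reflux with slow distillation of MeOH
Reagents that add atoms: none
Why: Acid-catalysed elimination of methanol from the dimethyl ketal gives the methyl enol ether, the usual access to 2-alkoxy vinyl ketones from α-keto ketals; removal of methanol drives the equilibrium and exclusion of water prevents hydrolysis to the diketone.

Step 8
Reactants: 11 methyl pyruvate
Product: 12 methyl 2-(trimethylsilyloxy)acrylate
Conditions: Me3SiCl, Et3N, CH2Cl2, 0 °C → rt; distillation
Reagents that add atoms: chlorotrimethylsilane, C[Si](C)(C)Cl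
Why: Soft enolisation and O-silylation of the acidic α-keto ester gives the silyl enol ether, a storable pyruvate enolate equivalent that cannot self-condense.

Step 9
Reactants: 10 methyl 2,5-dibromo-4-methoxy-3-[(3-methoxy-2-oxobut-3-en-1-yl)oxy]benzoate; 12 methyl 2-(trimethylsilyloxy)acrylate
Product: 15 methyl 2-[2,5-dibromo-6-methoxy-3-(methoxycarbonyl)phenoxy]-4-methoxy-3-oxocyclohex-1-ene-1-carboxylate (racemic), via Michael adduct 13 (not isolated), via aldol adduct 14 (not isolated)
Conditions: TiCl4, CH2Cl2, −78 °C; aq. NaHCO3 work-up; crude 13, TsOH (cat.), toluene, reflux (Dean–Stark)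
Reagents that add atoms: none
Why: TiCl4 binds the carbonyl and methoxy oxygens of 10 as a five-membered chelate, which ties up the lone pair that otherwise weakens the 1-methoxyvinyl ketone as an acceptor, and 12 adds through its CH2 carbon to the open terminus C4' (C3'–C4'); this is a Mukaiyama–Michael addition, and attack at the terminal carbon and not at the carbonyl is secured by the unsubstituted CH2 end and the soft, weakly nucleophilic donor. Work-up protonates the titanium enolate at C5' and frees the C2' ketone, so 13 carries a new stereocentre at C5' that nothing controls and that forms as the racemate. Under TsOH the ketone enolises toward C1', and this enol adds to the strongly electrophilic C2' keto ester carbonyl in a 6-(enolendo)-exo-trig aldol closure that forms ring B as 14 (C1'–C2'). Loss of water through the same enol then places the C1'=C2' double bond in conjugation with both the ketone and the ester, which removes the two uncontrolled centres of 14 and pulls the sequence forward. Overall this is a Robinson annulation with a pyruvate donor and an α-alkoxy vinyl ketone. The selectivity needed is one aldol among several enolisable positions, and ring size provides it, since C3' attacking C6' or C5' attacking C2' would give four-membered rings. Acid is used for the second stage because 15 is a β-aryloxy enoate from which an amine or alkoxide base could expel the ring A phenoxide by addition–elimination.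

Step 10
Reactants: 15 methyl 2-[2,5-dibromo-6-methoxy-3-(methoxycarbonyl)phenoxy]-4-methoxy-3-oxocyclohex-1-ene-1-carboxylate (racemic)
Product: 16 methyl 2,5-dibromo-3-[2-hydroxy-3-methoxy-6-(methoxycarbonyl)phenoxy]-4-methoxybenzoate
Conditions: DDQ, TsOH (cat.), 1,4-dioxane, 90 °C
Reagents that add atoms: none
Why: Dehydrogenation of a cyclohexenone to a phenol by a high-potential quinone; the acid-formed dienol loses hydride from C4' to DDQ, the resulting dienone shifts its C5' hydrogen to oxygen, and the racemic C5' centre disappears.

Step 11
Reactants: 16 methyl 2,5-dibromo-3-[2-hydroxy-3-methoxy-6-(methoxycarbonyl)phenoxy]-4-methoxybenzoate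
Product: 17 methyl 2,5-dibromo-3-[2,3-dimethoxy-6-(methoxycarbonyl)phenoxy]-4-methoxybenzoate
Conditions: MeI, K2CO3, DMF, rt
Reagents that add atoms: iodomethane, CI
Why: O-methylation of the phenol; capping the C6' oxygen removes its strong para direction toward C3' and, because the new methoxy group is twisted between two ortho substituents, leaves the C5' methoxy group as the controlling donor.

Step 12
Reactants: 17 methyl 2,5-dibromo-3-[2,3-dimethoxy-6-(methoxycarbonyl)phenoxy]-4-methoxybenzoate
Product: 18 methyl 2,5-dibromo-3-[4-bromo-2,3-dimethoxy-6-(methoxycarbonyl)phenoxy]-4-methoxybenzoate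
Conditions: N-bromosuccinimide, MeCN, rt
Reagents that add atoms: N-bromosuccinimide, O=C1CCC(=O)N1Br
Why: Electrophilic aromatic bromination at C4', which is ortho to the C5' methoxy group, para to the ether oxygen and meta to the ester, as in 2,3,4-trialkoxybenzoates; C3' is ortho to the ester, and ring A is deactivated by its ester and two bromines.

Step 13
Reactants: 18 methyl 2,5-dibromo-3-[4-bromo-2,3-dimethoxy-6-(methoxycarbonyl)phenoxy]-4-methoxybenzoate
Product: 19 methyl 2,5-dibromo-3-[4-bromo-2,3-dihydroxy-6-(methoxycarbonyl)phenoxy]-4-hydroxybenzoate
Conditions: BBr3, CH2Cl2, −78 → 0 °C; H2O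
Reagents that add atoms: none
Why: Lewis acid cleavage of the three aryl methyl ethers by bromide attack on the boron-activated methyl groups; the diaryl ether has no alkyl carbon to attack, and the methyl esters and aryl bromides should persist at or below 0 °C.

Step 14
Reactants: 19 methyl 2,5-dibromo-3-[4-bromo-2,3-dihydroxy-6-(methoxycarbonyl)phenoxy]-4-hydroxybenzoate
Product: 20 6-bromo-3-[2,5-dibromo-6-hydroxy-3-(hydroxymethyl)phenoxy]-4-(hydroxymethyl)benzene-1,2-diol (target)
Conditions: i-Bu2AlH (excess), THF, −78 → 0 °C; aq. potassium sodium tartrate
Reagents that add atoms: none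
Why: Hydride reduction of both esters to the benzylic alcohols after the three phenols have been converted to aluminium phenoxides; aryl bromides are inert to this hydride at low temperature, and the neutral tartrate work-up avoids acid-induced quinone methide formation.

## Compound list

1 | 2-bromo-3-hydroxy-4-methoxybenzaldehyde | COc1ccc(C=O)c(Br)c1O | starting material
2 | 3-acetoxy-2-bromo-4-methoxybenzaldehyde | COc1ccc(C=O)c(Br)c1OC(C)=O | intermediate
3 | 3-acetoxy-2,5-dibromo-4-methoxybenzaldehyde | COc1c(Br)cc(C=O)c(Br)c1OC(C)=O | intermediate
4 | 3-acetoxy-2,5-dibromo-4-methoxybenzoic acid | COc1c(Br)cc(C(=O)O)c(Br)c1OC(C)=O | intermediate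
5 | methyl 2,5-dibromo-3-hydroxy-4-methoxybenzoate | COC(=O)c1cc(Br)c(OC)c(O)c1Br | intermediate
6 | 3,3-dimethoxybutan-2-one | CC(=O)C(C)(OC)OC | starting material
7 | 3,3-dimethoxy-2-(trimethylsilyloxy)but-1-ene | C=C(O[Si](C)(C)C)C(C)(OC)OC | intermediate
8 | 1-bromo-3,3-dimethoxybutan-2-one | BrCC(=O)C(C)(OC)OC | intermediate
9 | methyl 2,5-dibromo-3-(3,3-dimethoxy-2-oxobutoxy)-4-methoxybenzoate | CC(OC)(OC)C(=O)COc1c(OC)c(Br)cc(C(=O)OC)c1Br | intermediate
10 | methyl 2,5-dibromo-4-methoxy-3-[(3-methoxy-2-oxobut-3-en-1-yl)oxy]benzoate | C=C(OC)C(=O)COc1c(OC)c(Br)cc(C(=O)OC)c1Br | intermediate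
11 | methyl pyruvate | CC(=O)C(=O)OC | starting material
12 | methyl 2-(trimethylsilyloxy)acrylate | C=C(O[Si](C)(C)C)C(=O)OC | intermediate
13 | methyl 7-[2,5-dibromo-6-methoxy-3-(methoxycarbonyl)phenoxy]-5-methoxy-2,6-dioxoheptanoate (racemic) | COC(=O)C(=O)CCC(OC)C(=O)COc1c(OC)c(Br)cc(C(=O)OC)c1Br | intermediate
14 | methyl 2-[2,5-dibromo-6-methoxy-3-(methoxycarbonyl)phenoxy]-1-hydroxy-4-methoxy-3-oxocyclohexane-1-carboxylate (racemic, mixture of diastereomers) | COC(=O)C1(O)CCC(OC)C(=O)C1Oc1c(OC)c(Br)cc(C(=O)OC)c1Br | intermediate
15 | methyl 2-[2,5-dibromo-6-methoxy-3-(methoxycarbonyl)phenoxy]-4-methoxy-3-oxocyclohex-1-ene-1-carboxylate (racemic) | COC(=O)C1=C(Oc2c(OC)c(Br)cc(C(=O)OC)c2Br)C(=O)C(OC)CC1 | intermediate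
16 | methyl 2,5-dibromo-3-[2-hydroxy-3-methoxy-6-(methoxycarbonyl)phenoxy]-4-methoxybenzoate | COC(=O)c1ccc(OC)c(O)c1Oc1c(OC)c(Br)cc(C(=O)OC)c1Br | intermediate
17 | methyl 2,5-dibromo-3-[2,3-dimethoxy-6-(methoxycarbonyl)phenoxy]-4-methoxybenzoate | COC(=O)c1ccc(OC)c(OC)c1Oc1c(OC)c(Br)cc(C(=O)OC)c1Br | intermediate
18 | methyl 2,5-dibromo-3-[4-bromo-2,3-dimethoxy-6-(methoxycarbonyl)phenoxy]-4-methoxybenzoate | COC(=O)c1cc(Br)c(OC)c(OC)c1Oc1c(OC)c(Br)cc(C(=O)OC)c1Br | intermediate
19 | methyl 2,5-dibromo-3-[4-bromo-2,3-dihydroxy-6-(methoxycarbonyl)phenoxy]-4-hydroxybenzoate | COC(=O)c1cc(Br)c(O)c(O)c1Oc1c(O)c(Br)cc(C(=O)OC)c1Br | intermediate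
20 | 6-bromo-3-[2,5-dibromo-6-hydroxy-3-(hydroxymethyl)phenoxy]-4-(hydroxymethyl)benzene-1,2-diol | OCc1cc(Br)c(O)c(Oc2c(CO)cc(Br)c(O)c2O)c1Br | target

## Step count and least certain steps

Total: 14 steps. Longest linear sequence: 12 steps (steps 1–4, 6, 7, 9–14, from 1 to 20).

**Step 9 (key step).** The most likely failure is in the first stage: the enol ether of 10 may be cleaved or the enone may polymerise under TiCl4 before the weakly nucleophilic 12 adds, or 12 may add to the carbonyl. Fallback, from 10, returning at 13: replace the Lewis acid addition by a base-catalysed Michael addition of a doubly activated pyruvate equivalent. A crossed Claisen condensation of the lithium enolate of tert-butyl acetate with dimethyl oxalate would give 4-tert-butyl 1-methyl 2-oxobutanedioate F1. F1 should add to 10 with catalytic Et3N to give the tert-butyl ester adduct F2. Trifluoroacetic acid in CH2Cl2 would then cleave the tert-butyl ester, and the resulting β-keto acid loses CO2 to give 13, which is cyclised to 15 with TsOH as in step 9.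

**Step 7.** The elimination may stall at equilibrium, and the enol ether may be hydrolysed by traces of water or polymerise on prolonged heating. Fallback, from 6, returning at 10: form the enone before the ether. Acid-catalysed loss of methanol from 6 with distillation gives 3-methoxybut-3-en-2-one F3. Its kinetic enolate is silylated to 2-methoxy-3-(trimethylsilyloxy)buta-1,3-diene F4. N-Bromosuccinimide gives 1-bromo-3-methoxybut-3-en-2-one F5, and alkylation of 5 with F5 (K2CO3, acetone, 0 °C → rt) gives 10 directly.

**Step 10.** Hydride abstraction from an enone that carries an ester may be slow, and the electron-rich guaiacol-type product may be oxidised further by the quinone at the temperature needed. Fallback, from 15, returning at 16: deprotonate at C5' with LiN(SiMe3)2 and trap with Me3SiCl to give the cross-conjugated silyl dienol ether F6. A Saegusa–Ito oxidation with Pd(OAc)2 (divalent palladium) in MeCN at rt gives the 2,5-dienone, which tautomerises to 16.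

**Step 14.** Loss of benzylic oxygen through quinone methide formation from the aluminium phenoxides, followed by hydride capture, would give methyl arenes; incomplete reduction of the deactivated phenoxide esters is the other risk. Fallback, from 18, returning at 20: reduce first. i-Bu2AlH on 18 gives the bis(benzyl alcohol) F7, in which no free phenol is present. BBr3 then cleaves the three methyl ethers and converts both alcohols to bromides, giving the bis(bromomethyl) triphenol F8. Mild hydrolysis in aqueous acetone with NaHCO3 gives 20.

**Step 12.** Substitution may go partly to C3' (para to the C6' methoxy group) if the ether oxygen and the C5' methoxy group direct less strongly than expected. Fallback, from 17, returning at 19: demethylate first with BBr3 to the triphenol diester F9. Then brominate with Br2 in AcOH at 0 °C, where the free C5' hydroxyl directs ortho to C4' as in protocatechuates and ring A has no activated free position.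

**Step 2.** The ring is deactivated, so substitution may be slow; if the acetate is cleaved by the acid formed, the free hydroxyl would send bromine to C6. Fallback, from 1, returning at 3: use hydroxyl direction instead. BBr3 on 1 gives 2-bromo-3,4-dihydroxybenzaldehyde F10. Bromination ortho to the C4 hydroxyl (Br2, AcOH) gives 2,5-dibromo-3,4-dihydroxybenzaldehyde F11. Selective methylation of the more acidic C4 hydroxyl, para to the formyl group (Li2CO3, MeI, DMF), gives 2,5-dibromo-3-hydroxy-4-methoxybenzaldehyde F12, and acetylation gives 3.

## Further compounds

F1 | step 9 | 4-tert-butyl 1-methyl 2-oxobutanedioate | COC(=O)C(=O)CC(=O)OC(C)(C)C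
F2 | step 9 | 4-tert-butyl 1-methyl 3-{4-[2,5-dibromo-6-methoxy-3-(methoxycarbonyl)phenoxy]-2-methoxy-3-oxobutyl}-2-oxobutanedioate (racemic, mixture of diastereomers) | COC(=O)C(=O)C(CC(OC)C(=O)COc1c(OC)c(Br)cc(C(=O)OC)c1Br)C(=O)OC(C)(C)C
F3 | step 7 | 3-methoxybut-3-en-2-one | C=C(OC)C(C)=O
F4 | step 7 | 2-methoxy-3-(trimethylsilyloxy)buta-1,3-diene | C=C(OC)C(=C)O[Si](C)(C)C
F5 | step 7 | 1-bromo-3-methoxybut-3-en-2-one | C=C(OC)C(=O)CBr
F6 | step 10 | methyl 2-[2,5-dibromo-6-methoxy-3-(methoxycarbonyl)phenoxy]-4-methoxy-3-(trimethylsilyloxy)cyclohexa-1,3-diene-1-carboxylate | COC(=O)C1=C(Oc2c(OC)c(Br)cc(C(=O)OC)c2Br)C(O[Si](C)(C)C)=C(OC)CC1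
F7 | step 14 | {2,5-dibromo-3-[4-bromo-6-(hydroxymethyl)-2,3-dimethoxyphenoxy]-4-methoxyphenyl}methanol | OCc1cc(Br)c(OC)c(OC)c1Oc1c(OC)c(Br)cc(CO)c1Br
F8 | step 14 | 6-bromo-4-(bromomethyl)-3-[2,5-dibromo-3-(bromomethyl)-6-hydroxyphenoxy]benzene-1,2-diol | BrCc1cc(Br)c(O)c(O)c1Oc1c(O)c(Br)cc(CBr)c1Br
F9 | step 12 | methyl 2,5-dibromo-3-[2,3-dihydroxy-6-(methoxycarbonyl)phenoxy]-4-hydroxybenzoate | COC(=O)c1ccc(O)c(O)c1Oc1c(O)c(Br)cc(C(=O)OC)c1Br
F10 | step 2 | 2-bromo-3,4-dihydroxybenzaldehyde | O=Cc1ccc(O)c(O)c1Br
F11 | step 2 | 2,5-dibromo-3,4-dihydroxybenzaldehyde | O=Cc1cc(Br)c(O)c(O)c1Br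
F12 | step 2 | 2,5-dibromo-3-hydroxy-4-methoxybenzaldehyde | COc1c(Br)cc(C=O)c(Br)c1O
A1 | alternative 1 | tert-butyl({2-bromo-3-[4-bromo-6-{[tert-butyl(dimethyl)silyl]oxymethyl}-2,3-bis(methoxymethoxy)phenoxy]-4-(4,4,5,5-tetramethyl-1,3,2-dioxaborolan-2-yl)phenyl}methoxy)dimethylsilane | CC(C)(C)[Si](C)(C)OCc1ccc(B2OC(C)(C)C(C)(C)O2)c(Oc2c(CO[Si](C)(C)C(C)(C)C)cc(Br)c(OCOC)c2OCOC)c1Br
A2 | alternative 1 | 3-{[tert-butyl(dimethyl)silyl]oxymethyl}-2-iodo-6-(4,4,5,5-tetramethyl-1,3,2-dioxaborolan-2-yl)phenyl trifluoromethanesulfonate | CC(C)(C)[Si](C)(C)OCc1ccc(B2OC(C)(C)C(C)(C)O2)c(OS(=O)(=O)C(F)(F)F)c1I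
A3 | alternative 1 | 4-bromo-6-{[tert-butyl(dimethyl)silyl]oxymethyl}-2,3-bis(methoxymethoxy)phenol | Oc1c(CO[Si](C)(C)C(C)(C)C)cc(Br)c(OCOC)c1OCOC
A4 | alternative 2 | methyl 5-bromo-2-(2,5-dibromo-3-formyl-6-methoxyphenoxy)-3-hydroxy-4-methoxybenzoate | COC(=O)c1cc(Br)c(OC)c(O)c1Oc1c(OC)c(Br)cc(C=O)c1Br
A5 | alternative 2 | 3-bromo-4-methoxyfuran | COc1cocc1Br
A6 | alternative 2 | methyl 3-(2,5-dibromo-3-formyl-6-methoxyphenoxy)prop-2-ynoate | COC(=O)C#COc1c(OC)c(Br)cc(C=O)c1Br
A7 | alternative 3 | methyl 5-bromo-2-[2-bromo-6-hydroxy-3-(methoxycarbonyl)phenoxy]-3,4-dimethoxybenzoate | COC(=O)c1ccc(O)c(Oc2c(C(=O)OC)cc(Br)c(OC)c2OC)c1Br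
A8 | alternative 3 | methyl 5-bromo-3,4-dimethoxy-2-{[(1Z,3E)-4-methoxy-2-(trimethylsilyloxy)buta-1,3-dien-1-yl]oxy}benzoate | CO/C=C/C(=C/Oc1c(C(=O)OC)cc(Br)c(OC)c1OC)O[Si](C)(C)C
A9 | alternative 3 | methyl 3-bromoprop-2-ynoate | COC(=O)C#CBr
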